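**Retrosynthetic overview**

1. Target 17 is (1S,4R,5S,6S)-5,6-dihydroxy-6-(hydroxymethyl)cyclohex-2-ene-1,4-diyl dibenzoate. It is traced back through acid deprotection (17 ⇐ 16), exchange of a silicon bridge for two benzoates (16 ⇐ 14), ketalisation (14 ⇐ 13) and a face-selective cis-dihydroxylation of a C5=C6 alkene (13 ⇐ 12).
2. Enabling feature: the oxygens on C1 and C4 are cis, and each of C1 and C4 lies between the C2=C3 alkene and the C5–C6 diol. At the C5=C6 oxidation level the carbocycle is therefore a cis-cyclohexa-2,5-diene-1,4-diol, i.e. two penta-1,4-dien-3-ol units joined head to head, whose two cis oxygens one silicon atom can bridge.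
3. Key disconnection: C2=C3 and C5–C6 (as C5=C6) are formed together by a double ring-closing metathesis of silaketal 10, made from (S)-dienol 7 and achiral penta-1,4-dien-3-ol 8. Ring order: seven-membered 1,3,2-dioxasilepine first, six-membered carbocycle second (2,4-dioxa-3-silabicyclo[3.2.2]nona-6,8-diene 12), dioxolane third; the silicon ring is removed in step 8 and the dioxolane in step 9.
4. Dienol 7 ⇐ lipase resolution of racemic 6 ⇐ 2-lithioallyl ether 5 + acrolein 4 ⇐ 4-methoxybenzyl alcohol 1 + 2,3-dibromopropene 2.

Key step: step 5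

Assumption (chemistry): the lipase follows its usual size rule for secondary alcohols (2-substituted propenyl group as the large substituent, vinyl as the medium one), so the (R)-alcohol is acetylated and the (S)-alcohol is recovered.

**Step 1**
Reactants: 1 4-methoxybenzyl alcohol; 2 2,3-dibromoprop-1-ene
Product: 3 1-{[(2-bromoprop-2-en-1-yl)oxy]methyl}-4-methoxybenzene
Conditions: NaH, THF, 0 °C → rt
Reagents that add atoms: none
Why: Williamson ether synthesis, in which the sodium alkoxide of 1 should displace only the allylic bromide of 2 (SN2), the vinylic C–Br bond being inert to substitution.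

**Step 2**
Reactants: 3 1-{[(2-bromoprop-2-en-1-yl)oxy]methyl}-4-methoxybenzene; 4 acrolein
Product: 6 rac-2-{[(4-methoxybenzyl)oxy]methyl}penta-1,4-dien-3-ol, via vinyllithium 5 (not isolated)
Conditions: t-BuLi (2.1 equiv), Et2O, −78 °C; then 4, −78 °C; aq NH4Cl
Reagents that add atoms: none
Why: Bromine–lithium exchange at −78 °C (the second equivalent of t-BuLi destroys t-BuBr) should give the 2-lithioallyl ether 5, which adds 1,2 to acrolein; the carbinol centre is racemic at this stage.

**Step 3**
Reactants: 6 rac-2-{[(4-methoxybenzyl)oxy]methyl}penta-1,4-dien-3-ol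
Product: 7 (3S)-2-{[(4-methoxybenzyl)oxy]methyl}penta-1,4-dien-3-ol
Conditions: immobilised Candida antarctica lipase B, vinyl acetate, MTBE, 30 °C, run slightly beyond half conversion; chromatography
Reagents that add atoms: none
Why: Lipase-catalysed kinetic resolution by irreversible transesterification, in which the enzyme should acetylate the (R)-enantiomer and leave enantioenriched (S)-alcohol 7; this step defines the absolute configuration of the whole route.

**Step 4**
Reactants: 8 penta-1,4-dien-3-ol; 7 (3S)-2-{[(4-methoxybenzyl)oxy]methyl}penta-1,4-dien-3-ol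
Product: 10 {[(3S)-2-{[(4-methoxybenzyl)oxy]methyl}penta-1,4-dien-3-yl]oxy}(penta-1,4-dien-3-yloxy)di(propan-2-yl)silane, via chlorosilane 9 (not isolated)
Conditions: 8, i-Pr2SiCl2 (1.05 equiv), imidazole, CH2Cl2, 0 °C; then 7, imidazole, DMAP (cat.), rt
Reagents that add atoms: dichlorodi(propan-2-yl)silane, CC(C)[Si](Cl)(Cl)C(C)C
Why: Stepwise silylation, in which the first chloride of i-Pr2SiCl2 is displaced much faster than the second for steric reasons, so chlorosilane 9 should form selectively and then be capped by 7 to give the unsymmetrical silaketal without touching the carbinol stereocentre.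

**Step 5**
Reactants: 10 {[(3S)-2-{[(4-methoxybenzyl)oxy]methyl}penta-1,4-dien-3-yl]oxy}(penta-1,4-dien-3-yloxy)di(propan-2-yl)silane
Product: 12 (1R,5S)-6-{[(4-methoxybenzyl)oxy]methyl}-3,3-di(propan-2-yl)-2,4-dioxa-3-silabicyclo[3.2.2]nona-6,8-diene, via dioxasilepine 11 (not isolated)
Conditions: second-generation Hoveyda–Grubbs catalyst RuCl2(SIMes)(=CH-C6H4-2-O-i-Pr) (10 mol %), 1,4-benzoquinone (20 mol %), toluene (2 mM), 80 °C, slow argon sparge
Reagents that add atoms: none
Why: A ruthenium alkylidene formed at a vinyl group first closes the seven-membered 1,3,2-dioxasilepine 11 across the O–Si–O tether (ring-closing olefin metathesis, ethene lost), and the alkylidene on the remaining vinyl group of the former divinylcarbinol then closes transannularly onto the 1,1-disubstituted alkene to give the carbocycle (second ethene lost). The closest known reactions are the temporary-silicon-tethered RCM of bis(allyloxy)silanes to cis-4,7-disubstituted dioxasilepines, including group-selective cyclisation of divinylcarbinol silaketals, and the RCM of 1,4,7-trienes to cyclohexa-1,4-dienes. Ring 1 (dioxasilepine) closes by RCM to an endocyclic cis alkene, and ring 2 (cyclohexa-1,4-diene) closes by transannular RCM that forms the trisubstituted alkene and completes the 2,4-dioxa-3-silabicyclo[3.2.2]nonadiene. The one new stereocentre, the carbinol carbon of achiral 8, is controlled by the tether, because only the vinyl group that places this C–O bond cis to the C–O bond of the (S)-centre can span the ring, so the bicycle can exist only with the cis-1,4-dioxygen pattern. The step needs cross-selectivity between the two dienols, group selectivity between the two vinyl groups of 8, and cyclisation over oligomerisation: the tether joins exactly one unit of each dienol and forbids a trans-bridged product, neither dienol can close on itself (that would be a cyclopropene), and high dilution favours ring closure. In the product the bridgehead C–O bonds lie orthogonal to both π bonds, so the bis-allylic diene should neither ionise nor aromatise.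

**Step 6**
Reactants: 12 (1R,5S)-6-{[(4-methoxybenzyl)oxy]methyl}-3,3-di(propan-2-yl)-2,4-dioxa-3-silabicyclo[3.2.2]nona-6,8-diene
Product: 13 (1R,5S,6S,7S)-6-{[(4-methoxybenzyl)oxy]methyl}-3,3-di(propan-2-yl)-2,4-dioxa-3-silabicyclo[3.2.2]non-8-ene-6,7-diol
Conditions: OsO4 (5 mol %), NMO (1.1 equiv), acetone/H2O (8:1), 0 °C → rt; aq Na2SO3
Reagents that add atoms: osmium tetroxide (catalytic oxygen carrier), O=[Os](=O)(=O)=O; N-methylmorpholine N-oxide, C[N+]1([O-])CCOCC1; water, O
Why: Catalytic OsO4/NMO cis-dihydroxylation, in which the more electron-rich trisubstituted C6=C7 alkene should react before the disubstituted C8=C9 alkene and OsO4 should approach from the face next to the other etheno bridge, because the two isopropyl groups on the O–Si–O bridge screen the opposite face; this sets both carbinol centres anti to the bridgehead oxygens.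

**Step 7**
Reactants: 13 (1R,5S,6S,7S)-6-{[(4-methoxybenzyl)oxy]methyl}-3,3-di(propan-2-yl)-2,4-dioxa-3-silabicyclo[3.2.2]non-8-ene-6,7-diol
Product: 14 6,7-O-isopropylidene acetal (acetonide) of 13
Conditions: 2,2-dimethoxypropane, PPTS (cat.), CH2Cl2, rt
Reagents that add atoms: 2,2-dimethoxypropane, COC(C)(C)OC
Why: Acid-catalysed transacetalisation of the cis-diol, held eclipsed on the bicycle, should give the dioxolane, while PPTS is too weak to cleave the hindered dialkoxydiisopropylsilane or the PMB ether.

**Step 8**
Reactants: 14 6,7-O-isopropylidene acetal (acetonide) of 13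
Product: 16 acetonide-protected PMB-protected cyclohex-2-ene-1,4-diyl dibenzoate (configuration as in 17), via diol 15 (not isolated)
Conditions: HF·pyridine, pyridine, THF, 0 °C → rt; then BzCl (excess), DMAP, 0 °C → rt
Reagents that add atoms: benzoyl chloride, O=C(Cl)c1ccccc1
Why: Fluoride-mediated desilylation cleaves both Si–O bonds of the bridge while acetonide and PMB ether survive the pyridine-buffered medium, and the two secondary allylic alcohols of 15 are then the only free hydroxyls for DMAP-catalysed benzoylation, which does not touch any stereocentre.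

**Step 9**
Reactants: 16 acetonide-protected PMB-protected cyclohex-2-ene-1,4-diyl dibenzoate
Product: 17 (1S,4R,5S,6S)-5,6-dihydroxy-6-(hydroxymethyl)cyclohex-2-ene-1,4-diyl dibenzoate
Conditions: TFA/CH2Cl2 (1:3), anisole (5 equiv), H2O (5 equiv), 0 °C → rt
Reagents that add atoms: none
Why: Acidolysis, in which aqueous TFA hydrolyses the isopropylidene ketal and ionises the 4-methoxybenzyl ether (cation trapped by anisole in a Friedel–Crafts alkylation), while the acid-stable benzoates and the allylic C–O bonds flanked by electron-withdrawing oxygens should survive.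

**Compound list**

1 | 4-methoxybenzyl alcohol | COc1ccc(CO)cc1 | starting material
2 | 2,3-dibromoprop-1-ene | C=C(Br)CBr | starting material
3 | 1-{[(2-bromoprop-2-en-1-yl)oxy]methyl}-4-methoxybenzene | C=C(Br)COCc1ccc(OC)cc1 | intermediate
4 | acrolein (prop-2-enal) | C=CC=O | starting material
5 | {3-[(4-methoxybenzyl)oxy]prop-1-en-2-yl}lithium (not isolated) | [Li]C(=C)COCc1ccc(OC)cc1 | intermediate
6 | rac-2-{[(4-methoxybenzyl)oxy]methyl}penta-1,4-dien-3-ol | C=CC(O)C(=C)COCc1ccc(OC)cc1 | intermediate
7 | (3S)-2-{[(4-methoxybenzyl)oxy]methyl}penta-1,4-dien-3-ol | C=C[C@H](O)C(=C)COCc1ccc(OC)cc1 | intermediate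
8 | penta-1,4-dien-3-ol | C=CC(O)C=C | starting material
9 | chloro(penta-1,4-dien-3-yloxy)di(propan-2-yl)silane (not isolated) | C=CC(C=C)O[Si](Cl)(C(C)C)C(C)C | intermediate
10 | {[(3S)-2-{[(4-methoxybenzyl)oxy]methyl}penta-1,4-dien-3-yl]oxy}(penta-1,4-dien-3-yloxy)di(propan-2-yl)silane | C=CC(C=C)O[Si](C(C)C)(C(C)C)O[C@@H](C=C)C(=C)COCc1ccc(OC)cc1 | intermediate
11 | cis-(4S,7S)-4-{3-[(4-methoxybenzyl)oxy]prop-1-en-2-yl}-2,2-di(propan-2-yl)-7-vinyl-4,7-dihydro-1,3,2-dioxasilepine (not isolated) | CC(C)[Si]2(C(C)C)O[C@H](C(=C)COCc1ccc(OC)cc1)C=C[C@@H](O2)C=C | intermediate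
12 | (1R,5S)-6-{[(4-methoxybenzyl)oxy]methyl}-3,3-di(propan-2-yl)-2,4-dioxa-3-silabicyclo[3.2.2]nona-6,8-diene | CC(C)[Si]2(C(C)C)O[C@H]1C=C[C@@H](O2)C=C1COCc3ccc(OC)cc3 | intermediate
13 | (1R,5S,6S,7S)-6-{[(4-methoxybenzyl)oxy]methyl}-3,3-di(propan-2-yl)-2,4-dioxa-3-silabicyclo[3.2.2]non-8-ene-6,7-diol (both hydroxyls on the face away from the O–Si–O bridge) | CC(C)[Si]2(C(C)C)O[C@H]1C=C[C@@H](O2)[C@H](O)[C@@]1(O)COCc3ccc(OC)cc3 | intermediate
14 | 6,7-O-isopropylidene acetal (acetonide) of 13; dioxolane cis-fused on the face away from the silicon bridge | CC(C)[Si]3(C(C)C)O[C@H]1C=C[C@@H](O3)[C@@H]2OC(C)(C)O[C@]12COCc4ccc(OC)cc4 | intermediate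
15 | 5,6-O-isopropylidene-6-C-{[(4-methoxybenzyl)oxy]methyl}cyclohex-2-ene-1,4,5,6-tetrol (numbering and configuration of 17: O-1 and O-4 cis, O-5 and O-6 cis and anti to them; not isolated) | O[C@H]1C=C[C@@H](O)[C@@H]2OC(C)(C)O[C@]12COCc3ccc(OC)cc3 | intermediate
16 | 1,4-di-O-benzoyl derivative of 15 | O=C(O[C@H]1C=C[C@@H](OC(=O)c3ccccc3)[C@@H]2OC(C)(C)O[C@]12COCc4ccc(OC)cc4)c5ccccc5 | intermediate
17 | (1S,4R,5S,6S)-5,6-dihydroxy-6-(hydroxymethyl)cyclohex-2-ene-1,4-diyl dibenzoate | O=C(O[C@H]1C=C[C@@H](OC(=O)c2ccccc2)[C@H](O)[C@@]1(O)CO)c1ccccc1 | target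

**Step count and risks**

Total steps: 9. Longest linear sequence: 9 steps (1 → 17); 8 is purchased and enters at step 4.

Step 5 (key step). The first ring closure may engage the vinyl group of 8 that leads to a trans-dioxasilepine, which cannot bicyclise. The transannular closure onto the 1,1-disubstituted alkene may also stall, leaving oligomerisation or alkene migration to take over. The fallback separates the two ring closures and drops the bridge for the second one. From 10, the first-generation Grubbs catalyst RuCl2(PCy3)2(=CHPh) (CH2Cl2, 40 °C), which is largely unreactive toward the 1,1-disubstituted alkene, should stop at the seven-membered ring, and cis-dioxasilepine 11 would be isolated (a trans isomer, if formed, is removed here). Bu4NF in THF then removes the tether to give the syn (Z)-triene diol (3S,4Z,6S)-2-{[(4-methoxybenzyl)oxy]methyl}octa-1,4,7-triene-3,6-diol F1, whose Z alkene holds the two remaining alkenes close. RCM of F1 with the second-generation Grubbs catalyst RuCl2(SIMes)(PCy3)(=CHPh) (CH2Cl2, 40 °C, dilute) closes an unstrained cyclohexa-1,4-diene, (1S,4R)-2-{[(4-methoxybenzyl)oxy]methyl}cyclohexa-2,5-diene-1,4-diol F2. Because F2 is prone to acid-induced dehydration to an arene, it is taken at once into i-Pr2Si(OTf)2, 2,6-lutidine, CH2Cl2, −40 °C, which re-bridges the cis-1,4-diol and returns the route to 12.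

Step 6. Site selectivity may be poor: osmylation of the disubstituted alkene or double dihydroxylation may compete, since only the substitution pattern distinguishes the two alkenes. The fallback uses a hydroxyl-directed osmylation. From 12, DDQ (CH2Cl2, pH 7 buffer, 0 °C) removes the PMB group to give the allylic alcohol [(1R,5S)-3,3-di(propan-2-yl)-2,4-dioxa-3-silabicyclo[3.2.2]nona-6,8-dien-6-yl]methanol F3; the bridgehead C–H bonds are orthogonal to the π bonds, so DDQ should not aromatise the diene. Stoichiometric OsO4·TMEDA (CH2Cl2, −78 °C; then ethylenediamine) is delivered by hydrogen bonding to the free hydroxyl and should therefore oxidise only the alkene that carries CH2OH, still from the face away from the silicon bridge. This gives the triol (1R,5S,6S,7S)-6-(hydroxymethyl)-3,3-di(propan-2-yl)-2,4-dioxa-3-silabicyclo[3.2.2]non-8-ene-6,7-diol F4. Selective re-etherification of the primary hydroxyl through the stannylene acetal (Bu2SnO, toluene, reflux; then PMBCl, Bu4NI, 60 °C) returns the route to 13.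

Step 3. The enzyme may discriminate poorly between a vinyl and a 2-substituted vinyl group, so the recovered alcohol may not reach useful enantiopurity. The fallback replaces the enzymatic kinetic resolution by separation of covalent diastereomers. From racemic 6, esterification with (S)-2-methoxy-2-phenylacetic acid (DCC, DMAP, CH2Cl2, 0 °C) gives two diastereomeric esters, the (S)-2-methoxy-2-phenylacetate of the (S)-alcohol F5 and the (S)-2-methoxy-2-phenylacetate of the (R)-alcohol F6. These are separated by chromatography (preparative HPLC if needed), with the configuration of each to be assigned from the shielding pattern of the mandelate. Saponification of F5 (LiOH, THF/H2O, 0 °C) returns the route to 7.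

**Further compounds**

F1 | step 5 | (3S,4Z,6S)-2-{[(4-methoxybenzyl)oxy]methyl}octa-1,4,7-triene-3,6-diol | O[C@H](C(=C)COCc1ccc(OC)cc1)/C=C\[C@@H](O)C=C
F2 | step 5 | (1S,4R)-2-{[(4-methoxybenzyl)oxy]methyl}cyclohexa-2,5-diene-1,4-diol | O[C@H]1C=C[C@@H](O)C=C1COCc2ccc(OC)cc2
F3 | step 6 | [(1R,5S)-3,3-di(propan-2-yl)-2,4-dioxa-3-silabicyclo[3.2.2]nona-6,8-dien-6-yl]methanol | CC(C)[Si]2(C(C)C)O[C@H]1C=C[C@@H](O2)C=C1CO
F4 | step 6 | (1R,5S,6S,7S)-6-(hydroxymethyl)-3,3-di(propan-2-yl)-2,4-dioxa-3-silabicyclo[3.2.2]non-8-ene-6,7-diol | CC(C)[Si]2(C(C)C)O[C@H]1C=C[C@@H](O2)[C@H](O)[C@@]1(O)CO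
F5 | step 3 | (3S)-2-{[(4-methoxybenzyl)oxy]methyl}penta-1,4-dien-3-yl (2S)-2-methoxy-2-phenylacetate | CO[C@H](C(=O)O[C@@H](C=C)C(=C)COCc1ccc(OC)cc1)c2ccccc2
F6 | step 3 | (3R)-2-{[(4-methoxybenzyl)oxy]methyl}penta-1,4-dien-3-yl (2S)-2-methoxy-2-phenylacetate | CO[C@H](C(=O)O[C@H](C=C)C(=C)COCc1ccc(OC)cc1)c2ccccc2
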